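4 questions stand on the flasks below, and I answer them through one concentration, c(nucleophile), the free nucleophile, which makes the coupling of electrophile and nucleophile pseudo-first-order in electrophile.

| setting | dusk | summer | noon |
|---|---|---|---|
| solid electrophile | 0.40 M | 0.40 M | 0.40 M |
| nucleophile | 0.440 M | 0.740 M | 0.570 M |
| time | 40 h | 40 h | 40 h |

    solid electrophile ⇌ electrophile, rate k1*(cs1 - [electrophile]) while solid is left; crystals form when [electrophile] > cs1 (cs1 = 0.20 M, k1 = 7.9 × 10⁻⁴ min⁻¹)
    target → over-reaction product (k2 = 8.0 × 10⁻⁴ min⁻¹)
    electrophile + target → side product (k3 = 0.0020 L mol⁻¹ min⁻¹)
    nucleophile + acid set free ⇌ protonated nucleophile, settled at all times (K4 = 1500 L mol⁻¹)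
    electrophile + nucleophile → acid set free + target (k5 = 0.0063 L mol⁻¹ min⁻¹)

- part of the solid electrophile that has reacted (what has only dissolved counts as not reacted) at the end, dusk
- part of the solid electrophile that has reacted (what has only dissolved counts as not reacted) at the end, summer
- part of the solid electrophile that has reacted (what has only dissolved counts as not reacted) at the end, noon
- what raising the concentration of nucleophile from its lowest to its highest value here does to the part of the solid electrophile that has reacted (what has only dissolved counts as not reacted) (changes below 5 percentage points count as none) (it rises / no change / it falls)

- a species is counted by the solid electrophile in it: one side product counts as two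
- given per volume of solution although it is solid: solid electrophile
- at the start none of the solid electrophile is in solution
- what has only dissolved of solid electrophile counts as not reacted
- run time (dusk): 40 h

At the start each coupling costs two nucleophiles, because K4 times c(nucleophile) stands at 660 for dusk, far above one, so the acid set free goes to a second nucleophile. I therefore carry the half-charge mark: half of the nucleophile charged, as a share of the solid electrophile charged. It is 55.0% for dusk, 71.2% for noon and 92.5% for summer.

With dissolved electrophile held steady, dissolving and coupling run in series, so their times add: the amount coupled over 0.00948 M h⁻¹, plus the logarithm of charged over free nucleophile, divided by 0.151 h⁻¹. I neglect the side product. By this reckoning dusk has 10.0% of its nucleophile free after 36.1 h, and summer has 25.0% free after 38.4 h.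

The weak link is that steady stock, since the solution starts empty. Filling it takes one over k1 plus k5 times c(nucleophile), which is 4.68 h for dusk and 3.06 h for summer, and this comes off the run time. Dusk keeps 35.3 h, so I commit to 49.5%. Summer keeps 36.9 h, so I commit to a little under 69.4%. For noon I take the free share of nucleophile midway between those of dusk and summer, which gives 58.7%. The part reacted rises.

The forecast differs from my numbers and says 52% for dusk, 67% for summer, 58% for noon and it rises, noting that “free nucleophile runs low late in the low-nucleophile runs”.

The flasks give 47.9% for dusk, 64.4% for summer and 56.3% for noon; it rises, by 17 percentage points. Dusk is not at rest at 40.0 h: 20% of its nucleophile is free and 30.6% of the charge is still solid. The same flask as dusk with 0.11 M of nucleophile has its mark at 13.7% and reads 15.1%, with 7.90% of its nucleophile free. After 400 h dusk stands at 76.9%, past its mark, with 0.336% of its nucleophile free and 0.0807 M of acid set free unbound. Noon reaches 90.0% and summer 99.8%.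

The numbers of this flask were chosen freely; the flask was simulated.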